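Its constants were drawn at random within sensible limits; the flask was simulated.

The substrate charge stands above the coupling partner charge, so 14.0 mM of substrate has no partner to couple with. The flasks differ in their free catalyst charge.

    substrate + free catalyst → catalyst intermediate A (k1 = 670 M⁻¹ h⁻¹)
    coupling partner + catalyst intermediate A ⇌ catalyst intermediate B (K2 = 43 M⁻¹, k2 = 650 M⁻¹ h⁻¹)
    catalyst intermediate B → catalyst intermediate C (k3 = 1.2 h⁻¹)
    catalyst intermediate C ⇌ released group + catalyst intermediate D (K4 = 0.032 M, k4 = 1.3 h⁻¹)
    catalyst intermediate D → free catalyst + target (k5 = 1.5 h⁻¹)
    2 catalyst intermediate C ⇌ resting dimer, settled at all times (K6 = 1400 M⁻¹)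
    coupling partner → decomposition product (k7 = 1.9 × 10⁻⁴ h⁻¹)
    catalyst intermediate B + capture agent → trapped intermediate (k8 = 36 M⁻¹ h⁻¹)

| flask | substrate | coupling partner | capture agent | free catalyst | time |
|---|---|---|---|---|---|
| Friday's | 0.035 M | 0.0210 M | 1.75 mM | 5.0 mM | 2.0 d |
| Sunday's | 0.035 M | 0.0210 M | 1.75 mM | 8.0 mM | 2.0 d |
| Tuesday's | 0.035 M | 0.0210 M | 1.75 mM | 12 mM | 2.0 d |
| Thursday's | 0.035 M | 0.0210 M | 1.75 mM | 15 mM | 2.0 d |
| Wednesday's | 0.035 M | 0.0210 M | 1.75 mM | 25 mM | 2.0 d |

- percentages count the substrate that a species holds: one resting dimer counts as two
- a step written with two of one species runs at k times the square of its concentration and takes two of it each time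
- "hardly changes" means that all values lie within two and a half points (for a concentration: within two and a half percent of the largest)
- run time (Friday's): 2.0 d

1. amount of target at the end, in percent of the substrate charged for Friday's, Sunday's, Tuesday's, Thursday's, Wednesday's, in this order
2. how that number moves from the first to the last of them (falls all the way / hardly changes / rises, then falls / rises all the way / falls, then rises)

I reckon by hand, each step using the last.

1. The zero of my scale is the clean case, in which each coupling partner ends as target. The coupling partner is the limiting reagent, so the ceiling is 60.0% of the substrate charged.

2. I measure losses down from that ceiling. Catalyst intermediate B can return to catalyst intermediate A, which wastes nothing, or leave for good by two exits: forward at 1.2 h⁻¹, or into trapped intermediate at 36 M⁻¹ h⁻¹ times [capture agent]. I divide the trapping constant by the forward constant and call the result the trap factor, a selectivity factor: the odds of trapping against going forward, per unit of [capture agent] 30.0 M⁻¹. It contains no catalyst concentration.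

3. With [capture agent] at its charge, the odds are 0.0525, so trapping takes a share of 4.99% of the coupling partner that leaves catalyst intermediate B.

4. Next I check the time on Friday's, the flask with the lowest catalyst charge. Suppose its catalyst stands as catalyst intermediate A while the coupling partner thins out. The coupling partner then falls pseudo-first-order at 0.258 h⁻¹, with a half-life of 2.69 h. This is optimistic, as it counts no catalyst in the resting dimer, but the run is 17.9 such half-lives long. I therefore take the coupling partner as consumed.

5. I commit to the ceiling less the share: 57.0%, the same at 5.0 mM and at 25 mM, so a flat row.

6. The weak link is holding [capture agent] at its charge: trapping consumes it. In my reckoning, [capture agent] drops per unit of target formed by the trap factor times [capture agent], which is an exponential fall with [target]. At the target of step 5, [capture agent] stands at 0.962 mM. The coupling partner lost is then 0.788 mM, which lifts my number to 57.7%.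

The forecast, slightly below mine, gives 57.1%, 57.4%, 57.5%, 57.6% and 57.6%, says the row hardly changes, and has the loss “set by the ratio of trapping to forward flow”.

The simulation gives 57.3%, 57.6%, 57.7%, 57.7% and 57.7%, so the row hardly changes.

Wednesday's, with 25 mM of free catalyst, ends with 0% of its coupling partner left, and that shortage holds the target down: without it, the target goes from 57.7% to 96.8%. The trap factor applied to Wednesday's target predicts that 54.6% of the capture agent remains, and the flask holds 54.6%. Applied to Friday's target, it predicts 54.8%, and that flask holds 54.7%. The trapped intermediate is 15.8% of Friday's catalyst, or 0.790 mM, and 3.18% of Wednesday's, or 0.795 mM.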